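# Proposed synthesis of (2S,3S,4S,5S)-2,5-bis(4-hydroxy-3-methoxyphenyl)-3,4-bis(hydroxymethyl)tetrahydrofuran (17)

## The problem

Target 17 is one oxolane ring (O1, C2, C3, C4, C5) with 4-hydroxy-3-methoxyphenyl groups on C2 and C5 and hydroxymethyl groups (carbons C3' and C4') on C3 and C4. All four ring carbons are stereocentres, (2S,3S,4S,5S), and the molecule is C2-symmetric: aryl and hydroxymethyl are cis at C2/C3 and at C4/C5, and the two hydroxymethyl groups are trans. This cis,trans,cis array is not the thermodynamic one. Equilibration, or ring closure through benzylic cations, would put each aryl group trans to its neighbour, so every centre must be set kinetically. C2 and C5 are p-oxygenated benzylic ether carbons: acid ionises them (epimerisation), and they are the bonds most at risk in a final hydrogenolysis. The phenols are oxidation-prone and are best unveiled last. One centre made by an enantioselective carbonyl addition (C2) can govern C3 by 1,2-induction, and the hydroxymethyl group on C3 can then steer a reagent to one face of C4 and C5 if these two atoms stay planar until late. The enabling feature is that C3 and C4, with C4' at the carboxyl level, are the β- and α-carbons of an enoate whose γ-carbon C2 already bears O1. C3' can therefore enter as a nucleophile at C3, C5 as an aroyl electrophile at C4, and O1 can close onto the C5 carbonyl.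

## Retrosynthesis

**17 ⇒ 16.** The two phenol O–H bonds are traced back to benzyl ethers. Benzyl survives organometallic, hydride, fluoride/peroxide and homogeneous hydrogenation conditions, and both aryl rings carry the same group, so the symmetry is kept. The forward step must cleave aryl benzyl ethers without touching the ring benzylic C–O bonds.

**16 ⇒ 15.** The C4' alcohol is taken back to a methyl ester. This costs one reduction but identifies C4 as the α-carbon of an ester, which the key step needs. The forward reduction must not epimerise C4.

**15 ⇒ 14.** The C4–H and C5–H bonds are cut, removing two stereocentres and giving the dihydrofuran ester 14. Cutting O1–C5 instead, by cationic etherification, would give the trans arrangement at C5. The forward step must add H2 to the face bearing the C3 hydroxymethyl and C2 aryl groups, the more hindered one. An undirected catalyst would give the all-cis isomer, so the free C3' hydroxyl is used as a directing group.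

**14 ⇒ 13.** The C3'–O bond is traced to a C3'–Si bond (Tamao–Fleming oxidation). This lets C3' be introduced as a carbon nucleophile; an oxygenated carbanion would be harder to make and to unmask. The oxidation must leave the enol ether and ester alone.

**13 ⇒ 5 + 9 + 7.** Three bonds are cut together: C3–C3' (conjugate addition of Grignard reagent 9 to Z-enoate 5), C4–C5 (acylation of the enolate by aroyl chloride 7) and O1–C5 (hemiketalisation and dehydration). Having C5 at the acyl level avoids an aldol-level cut, which would create two more centres to control, and lets the ring close by carbonyl addition with no benzylic cation. The precursors carry one stereocentre between them. The forward reaction needs syn 1,2-induction from C2 and C-acylation of the enolate.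

**5 ⇒ 4 ⇒ 3 ⇒ 1 + 2.** The Z-alkene is taken back to the alkyne 4 (semi-hydrogenation), the silyl ether to alcohol 3, and the C2–alkyne bond is cut to give aldehyde 1 and methyl propiolate 2. One catalytic asymmetric alkynylation sets the only stereocentre that is not substrate-controlled. The silyl ether prevents lactonisation of the Z-γ-hydroxy enoate.

**7 ⇒ 6 and 9 ⇒ 8.** The acid chloride comes from acid 6, and the Grignard reagent from chloromethylsilane 8.

## Roads not taken

**Alternative 1:** The cut is C2–C3 and C4–C5 around a C3–C4 core supplied by the menthyloxy butenolide A1 (its acetal carbon is C3', its carbonyl C4'). In the forward step lithiated dithiane A2 adds to the β-carbon of A1 anti to the menthyloxy group, and the lactone enolate is trapped by aldehyde 1 to give A3; no ring closes.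
- Merits: this three-component coupling is very well precedented in lignan chemistry, the auxiliary is cheap and crystalline, and the 3,4-trans relation comes out of it directly. In reliability of its key step this road is better than the chosen one.
- Weak points for 17: C2 arrives as a thioketal and C5 as a carbinol. The oxolane must later be closed by dehydrative etherification between electron-rich benzylic centres, which runs through benzylic cations and places aryl trans to its neighbour, the opposite of what 17 needs at both ends. Acetal cleavage, dethioketalisation and two reductions add length.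
- Comparison: the chosen plan offers a less proven coupling, but it closes the ring at the acyl level in the same operation, has C2 fixed beforehand and sets C5 by syn hydrogenation.

**Alternative 2:** The cut is C4–C5 and the lactone C–O bond at C2, giving succinate mono-imide A4 and aldehyde 1. In the forward step a MgCl2/Et3N/Me3SiCl-promoted anti-aldol and acidic work-up give the cis paraconic lactone A5.
- Merits: absolute configuration and the C4/C5-cis relation come from a recoverable auxiliary in one operation. For this pair of centres it is more trustworthy than the hindered-face hydrogenation of the chosen plan.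
- Weak points: A5 holds one aryl group only. C3' must enter by enolate alkylation next to the more acidic imide α-carbon C4 (regiochemistry, epimerisation). The second aryl group needs organometallic addition to the lactone and a Lewis-acid silane reduction at C2 beside the acid-labile C5 benzylic ether. Auxiliary removal follows.
- Comparison: the sequence is linear, builds one bond per step and is at least as long. The chosen plan sets convergence against the better C4/C5 control: both aryl carbons and C3' are in place after one step, and no Lewis acid is used once the ring exists.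

**Alternative 3:** The cut is O1–C5 and C2–H. In the forward step BF3·OEt2 activates keto-β-lactone A6, the ketone oxygen opens the lactone at benzylic C5 with inversion, and Et3SiH reduces the 2-aryl oxocarbenium ion anti to the C3 substituent, giving acid A7.
- Merits: the ring and two stereocentres form together under stereoelectronic control, and the cis,trans,cis pattern follows directly. Hydride delivery at C2 is inherently more reliable than the directed hydrogenation here.
- Weak points: A6 already has three stereocentres and a strained ring, so most of the work lies before the key step. The C5 aryl group must be deactivated as a pivalate while the other stays a benzyl ether, which loses the symmetry. BF3 meets electron-rich benzyl ethers, and the acid and an alkyl benzyl ether remain to be processed.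
- Comparison: the chosen plan assembles the skeleton from three simple pieces with uniform protection, at the price of a riskier hydrogenation.

Key step: step 6

**Remarks.**
- Ar = 4-(benzyloxy)-3-methoxyphenyl.
- Locants C2–C5, C3', C4' refer to the target ring (C2 from aldehyde 1, C5 from acid chloride 7). The systematic names of 13–15 number the ring from the other end.
- Assumption: 1, 2, 6 and 8 are purchased.
- Assumption: the (S,S)-ProPhenol–zinc catalyst is taken to add the alkynyl group to the Si face of 1; if the opposite sense is found, the (R,R)-ligand is used and nothing else changes.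

## Route

Step 1
Reactants: 1 4-(benzyloxy)-3-methoxybenzaldehyde; 2 methyl propiolate
Product: 3 methyl (R)-4-Ar-4-hydroxybut-2-ynoate
Conditions: 2 (3 equiv), Me2Zn (3 equiv), (S,S)-ProPhenol (10 mol %), Ph3PO (20 mol %), toluene, 0 °C
Reagents that add atoms: none
Why: Zinc–ProPhenol-catalysed asymmetric alkynylation: Me2Zn deprotonates 2 and the dinuclear zinc–ligand complex binds aldehyde and alkynylzinc so that the alkynyl group reaches the Si face of 1, setting C2 (R here because the alkynyl group outranks aryl); the enantiomeric purity and sense should be checked by Mosher ester analysis.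

Step 2
Reactants: 3 methyl (R)-4-Ar-4-hydroxybut-2-ynoate
Product: 4 methyl (R)-4-Ar-4-(triethylsilyloxy)but-2-ynoate
Conditions: TESOTf, 2,6-lutidine, CH2Cl2, −78 °C
Reagents that add atoms: triethylsilyl trifluoromethanesulfonate, CC[Si](CC)(CC)OS(=O)(=O)C(F)(F)F
Why: Silylation of a secondary alcohol with a silyl triflate and a hindered base; nucleophilic amines are avoided because they add to the ynoate, and the silyl ether later prevents lactonisation of the Z-enoate.

Step 3
Reactants: 4 methyl (R)-4-Ar-4-(triethylsilyloxy)but-2-ynoate
Product: 5 methyl (S,Z)-4-Ar-4-(triethylsilyloxy)but-2-enoate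
Conditions: H2 (1 atm), Pd/CaCO3 poisoned with Pb(OAc)2 (Lindlar catalyst), quinoline, EtOAc, rt
Reagents that add atoms: none
Why: Lindlar semi-hydrogenation: syn addition of H2 on the poisoned palladium surface should give the Z-enoate and leave benzyl and silyl ethers alone; the stereocentre is untouched (the descriptor changes to S only because alkenyl ranks below aryl).

Step 4
Reactants: 6 4-(benzyloxy)-3-methoxybenzoic acid
Product: 7 4-(benzyloxy)-3-methoxybenzoyl chloride
Conditions: (COCl)2, DMF (cat.), CH2Cl2, 0 °C → rt; evaporate, use crude
Reagents that add atoms: oxalyl chloride, O=C(Cl)C(=O)Cl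
Why: Acid chloride formation through the chloroiminium species generated from DMF; the aryl benzyl ether is stable to these conditions.

Step 5
Reactants: 8 (chloromethyl)dimethyl(propan-2-yloxy)silane
Product: 9 {[dimethyl(propan-2-yloxy)silyl]methyl}magnesium chloride
Conditions: Mg turnings, BrCH2CH2Br (cat.), THF, reflux then rt; titrate, use as solution
Reagents that add atoms: magnesium, [Mg]
Why: Grignard formation from an α-silyl alkyl chloride; this reagent is the standard nucleophilic hydroxymethyl equivalent.

Step 6
Reactants: 5 methyl (S,Z)-4-Ar-4-(triethylsilyloxy)but-2-enoate; 9 {[dimethyl(propan-2-yloxy)silyl]methyl}magnesium chloride; 7 4-(benzyloxy)-3-methoxybenzoyl chloride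
Product: 13 methyl (4R,5S)-2,5-bis(Ar)-4-{[dimethyl(propan-2-yloxy)silyl]methyl}-4,5-dihydrofuran-3-carboxylate, via magnesium enolate 10 (not isolated), via keto ester 11 (not isolated), via cyclic hemiketal 12 (not isolated)
Conditions: 9 (1.3 equiv), CuI (10 mol %), THF, −78 → −40 °C; then 7 (2 equiv), −78 → 0 °C; then i-PrOH, camphorsulfonic acid, 0 °C → rt
Reagents that add atoms: none
Why: Transmetallation of 9 to CuI gives a silylmethylcuprate of monovalent copper that binds the Z-enoate as a π-complex, adds at C3 (trivalent copper) and reductively eliminates, forming C3–C3' and the chloromagnesium enolate 10; the closest known reaction type is the CuI-catalysed 1,4-addition of this hydroxymethyl equivalent to enones and of Grignard reagents to enoates. Enolate 10 is then C-acylated by 7 in a crossed Claisen-type acylation (C4–C5) to give 11 as a mixture at C4, which does not matter. Acid-catalysed isopropanolysis removes the triethylsilyl group (the isopropoxysilane can only exchange with its own alcohol), the freed C2 hydroxyl adds to the aryl ketone in a 5-exo-trig closure (O1–C5) to hemiketal 12, and loss of water gives the enol ether conjugated with the ester, in which C4 and C5 are planar again. The only new stereocentre that survives is C3, and it is controlled by C2: A1,3 strain with the cis ester holds the C2–H bond in the plane of the Z-enoate, the aryl and silyloxy groups cover the two faces, and the cuprate should add anti to the aryl group, past the oxygen whose silyl group can turn outwards. That face gives the syn adduct (silylmethyl and silyloxy syn in the extended chain), which is 2,3-cis once O1 is in the ring; addition anti to the C–O bond would give the trans series. The step needs 1,4- over 1,2-addition (soft cuprate, hindered α-silyl Grignard reagent), syn facial selectivity (Z geometry from step 3, moderate size of the triethylsilyl group), C- over O-acylation (chelated magnesium ester enolate) and closure on the ketone and not on the ester (the ketone is the better electrophile and the dehydration is irreversible).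

Step 7
Reactants: 13 methyl (4R,5S)-2,5-bis(Ar)-4-{[dimethyl(propan-2-yloxy)silyl]methyl}-4,5-dihydrofuran-3-carboxylate
Product: 14 methyl (4S,5S)-2,5-bis(Ar)-4-(hydroxymethyl)-4,5-dihydrofuran-3-carboxylate
Conditions: 30% H2O2, KF, KHCO3, THF/MeOH (1:1), rt
Reagents that add atoms: hydrogen peroxide, OO
Why: Tamao–Fleming oxidation: fluoride gives a pentacoordinate silicate, hydroperoxide adds and C3' migrates from silicon to oxygen, leaving C3 untouched (its descriptor changes only by priority); the buffered conditions should spare the vinylogous carbonate, whose low electrophilicity and ring-fusion alkene also disfavour lactonisation.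

Step 8
Reactants: 14 methyl (4S,5S)-2,5-bis(Ar)-4-(hydroxymethyl)-4,5-dihydrofuran-3-carboxylate
Product: 15 methyl (2S,3R,4S,5S)-2,5-bis(Ar)-4-(hydroxymethyl)tetrahydrofuran-3-carboxylate
Conditions: H2 (50 bar), [Ir(cod)(PCy3)(py)][B(3,5-(CF3)2C6H3)4] (5–10 mol %), CH2Cl2, rt
Reagents that add atoms: none
Why: Hydroxyl-directed homogeneous hydrogenation: the cationic iridium centre binds the C3' hydroxyl and the alkene and should add both hydrogens to the face cis to the hydroxymethyl group, so the ester on C4 and the aryl group on C5 end up cis to each other and trans to C3 and C2. The non-coordinating anion and pressure are chosen for the tetrasubstituted alkene; this catalyst does not cleave benzyl ethers.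

Step 9
Reactants: 15 methyl (2S,3R,4S,5S)-2,5-bis(Ar)-4-(hydroxymethyl)tetrahydrofuran-3-carboxylate
Product: 16 [(2S,3S,4S,5S)-2,5-bis(Ar)tetrahydrofuran-3,4-diyl]dimethanol
Conditions: LiAlH4, THF, −20 → 0 °C
Reagents that add atoms: none
Why: Hydride reduction of the ester to the primary alcohol; reduction should outpace enolisation so C4 keeps its configuration, and the trans hydroxy ester cannot lactonise.

Step 10
Reactants: 16 [(2S,3S,4S,5S)-2,5-bis(Ar)tetrahydrofuran-3,4-diyl]dimethanol
Product: 17 4,4'-[(2S,3S,4S,5S)-3,4-bis(hydroxymethyl)tetrahydrofuran-2,5-diyl]bis(2-methoxyphenol)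
Conditions: H2 (1 atm), 10% Pd/C, EtOAc, rt, stopped at full conversion; neutral work-up
Reagents that add atoms: none
Why: Catalytic hydrogenolysis of aryl benzyl ethers, which are cleaved much faster than the ring's dialkyl benzylic ethers in a neutral, aprotic solvent; neutral work-up avoids quinone-methide epimerisation at C2 and C5.

## Compound list

1 | 4-(benzyloxy)-3-methoxybenzaldehyde | COc1cc(C=O)ccc1OCc1ccccc1 | starting material
2 | methyl prop-2-ynoate (methyl propiolate) | C#CC(=O)OC | starting material
3 | methyl (R)-4-[4-(benzyloxy)-3-methoxyphenyl]-4-hydroxybut-2-ynoate | COc1cc([C@H](C#CC(=O)OC)O)ccc1OCc1ccccc1 | intermediate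
4 | methyl (R)-4-[4-(benzyloxy)-3-methoxyphenyl]-4-[(triethylsilyl)oxy]but-2-ynoate | COc1cc([C@H](C#CC(=O)OC)O[Si](CC)(CC)CC)ccc1OCc1ccccc1 | intermediate
5 | methyl (S,Z)-4-[4-(benzyloxy)-3-methoxyphenyl]-4-[(triethylsilyl)oxy]but-2-enoate | COc1cc([C@H](/C=C\C(=O)OC)O[Si](CC)(CC)CC)ccc1OCc1ccccc1 | intermediate
6 | 4-(benzyloxy)-3-methoxybenzoic acid | COc1cc(C(=O)O)ccc1OCc1ccccc1 | starting material
7 | 4-(benzyloxy)-3-methoxybenzoyl chloride | COc1cc(C(=O)Cl)ccc1OCc1ccccc1 | intermediate
8 | (chloromethyl)dimethyl(propan-2-yloxy)silane | CC(C)O[Si](C)(C)CCl | starting material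
9 | {[dimethyl(propan-2-yloxy)silyl]methyl}magnesium chloride | CC(C)O[Si](C)(C)C[Mg]Cl | intermediate
10 | chloromagnesium enolate of methyl (3R,4S)-4-[4-(benzyloxy)-3-methoxyphenyl]-3-{[dimethyl(propan-2-yloxy)silyl]methyl}-4-[(triethylsilyl)oxy]butanoate | COc1cc([C@@H](O[Si](CC)(CC)CC)[C@H](C[Si](C)(C)OC(C)C)C=C(OC)O[Mg]Cl)ccc1OCc1ccccc1 | intermediate
11 | methyl (3R,4S)-2-[4-(benzyloxy)-3-methoxybenzoyl]-4-[4-(benzyloxy)-3-methoxyphenyl]-3-{[dimethyl(propan-2-yloxy)silyl]methyl}-4-[(triethylsilyl)oxy]butanoate (both C2 epimers) | COc1cc([C@@H](O[Si](CC)(CC)CC)[C@H](C[Si](C)(C)OC(C)C)C(C(=O)OC)C(=O)c2ccc(OCc3ccccc3)c(OC)c2)ccc1OCc1ccccc1 | intermediate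
12 | methyl (4R,5S)-2,5-bis[4-(benzyloxy)-3-methoxyphenyl]-4-{[dimethyl(propan-2-yloxy)silyl]methyl}-2-hydroxytetrahydrofuran-3-carboxylate (mixture at C2 and C3) | COc1cc([C@H]2OC(O)(c3ccc(OCc4ccccc4)c(OC)c3)C(C(=O)OC)[C@H]2C[Si](C)(C)OC(C)C)ccc1OCc1ccccc1 | intermediate
13 | methyl (4R,5S)-2,5-bis[4-(benzyloxy)-3-methoxyphenyl]-4-{[dimethyl(propan-2-yloxy)silyl]methyl}-4,5-dihydrofuran-3-carboxylate | COc1cc([C@H]2OC(c3ccc(OCc4ccccc4)c(OC)c3)=C(C(=O)OC)[C@H]2C[Si](C)(C)OC(C)C)ccc1OCc1ccccc1 | intermediate
14 | methyl (4S,5S)-2,5-bis[4-(benzyloxy)-3-methoxyphenyl]-4-(hydroxymethyl)-4,5-dihydrofuran-3-carboxylate | COc1cc([C@H]2OC(c3ccc(OCc4ccccc4)c(OC)c3)=C(C(=O)OC)[C@H]2CO)ccc1OCc1ccccc1 | intermediate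
15 | methyl (2S,3R,4S,5S)-2,5-bis[4-(benzyloxy)-3-methoxyphenyl]-4-(hydroxymethyl)tetrahydrofuran-3-carboxylate | COc1cc([C@H]2O[C@H](c3ccc(OCc4ccccc4)c(OC)c3)[C@H](C(=O)OC)[C@H]2CO)ccc1OCc1ccccc1 | intermediate
16 | {(2S,3S,4S,5S)-2,5-bis[4-(benzyloxy)-3-methoxyphenyl]tetrahydrofuran-3,4-diyl}dimethanol | COc1cc([C@H]2O[C@H](c3ccc(OCc4ccccc4)c(OC)c3)[C@H](CO)[C@H]2CO)ccc1OCc1ccccc1 | intermediate
17 | 4,4'-[(2S,3S,4S,5S)-3,4-bis(hydroxymethyl)tetrahydrofuran-2,5-diyl]bis(2-methoxyphenol) | COc1cc([C@H]2O[C@H](c3ccc(O)c(OC)c3)[C@H](CO)[C@H]2CO)ccc1O | target

## Step count and least certain steps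

Total: 10 steps. Longest linear sequence: 8 steps (steps 1, 2, 3, 6, 7, 8, 9, 10).

**Step 6 (key step).** Three things are most likely to go wrong:
- Erosion or reversal of facial selectivity in the conjugate addition. Attack anti to the C–O bond is the electronically preferred alternative and leads to the 2,3-trans series, and copper can isomerise the Z-enoate to the E-enoate.
- Incomplete C-acylation, because the β-keto ester product is acidic enough to quench unreacted enolate.
- Ionisation of the p-alkoxybenzylic C2–O bond if the acid stage is pushed too hard.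

Fallback: the sequence is split, setting out from 5 and returning at 11. Conjugate addition of 9 alone (CuI, THF, −78 °C, NH4Cl quench; if reagent control is needed, CuI with (R)- or (S)-Tol-BINAP) should give methyl (3R,4S)-4-[4-(benzyloxy)-3-methoxyphenyl]-3-{[dimethyl(propan-2-yloxy)silyl]methyl}-4-[(triethylsilyl)oxy]butanoate F1, which can be freed of the minor diastereomer. Its lithium enolate (LiN(i-Pr)2, THF, −78 °C) is added to aldehyde 1 to give the aldol methyl (3R,4S)-2-{[4-(benzyloxy)-3-methoxyphenyl](hydroxy)methyl}-4-[4-(benzyloxy)-3-methoxyphenyl]-3-{[dimethyl(propan-2-yloxy)silyl]methyl}-4-[(triethylsilyl)oxy]butanoate F2 as a diastereomer mixture. Buffered Dess–Martin oxidation returns to keto ester 11, which is carried to 13 with camphorsulfonic acid in i-PrOH as in the route.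

**Step 8.** The tetrasubstituted push-pull alkene may not turn over, or hydrogen may come from the open face if the ester carbonyl competes with the hydroxyl for iridium; that would give the all-cis isomer. Fallback: control is moved from the substrate to the catalyst. Setting out from 14, hydrogenation with a chiral cationic iridium phosphine–oxazoline complex, [Ir(cod)(L)][B(3,5-(CF3)2C6H3)4] with L = (S)- or (R)-4-tert-butyl-2-[2-(diphenylphosphino)phenyl]-4,5-dihydrooxazole, under 50–100 bar H2, with the ligand antipode matched to the lower face, returns to 15 (no new compound: F0).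

**Step 1.** Enantioselectivity may be insufficient, or the facial sense opposite, with this electron-rich aldehyde, and the propiolate zinc species may oligomerise. Fallback: resolution instead of asymmetric catalysis, setting out from 1 and 2 and returning at 3. Addition of lithiated 2 (LiN(SiMe3)2, THF, −78 °C) to 1 gives racemic methyl 4-[4-(benzyloxy)-3-methoxyphenyl]-4-hydroxybut-2-ynoate F3. Lipase-catalysed acetylation with vinyl acetate should, by the empirical rule for secondary alcohols with aryl as the larger group, convert the (S)-enantiomer into methyl (S)-4-acetoxy-4-[4-(benzyloxy)-3-methoxyphenyl]but-2-ynoate F4 and leave (R)-3.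

**Step 10.** Hydrogenolysis of the ring benzylic C–O bonds at C2 and C5 may compete, since both are activated by electron-rich aryl groups. Fallback: electron-transfer debenzylation instead of catalytic hydrogenation, setting out from 16 and returning at 17. Lithium 4,4'-di-tert-butylbiphenylide (excess, THF, −78 °C) should reduce the unsubstituted phenyl ring of each benzyl group and expel a phenoxide. The guaiacyl rings are harder to reduce and would have to expel an alkoxide (no new compound: F0).

## Further compounds

F1 | step 6 | methyl (3R,4S)-4-[4-(benzyloxy)-3-methoxyphenyl]-3-{[dimethyl(propan-2-yloxy)silyl]methyl}-4-[(triethylsilyl)oxy]butanoate | COc1cc([C@@H](O[Si](CC)(CC)CC)[C@H](C[Si](C)(C)OC(C)C)CC(=O)OC)ccc1OCc1ccccc1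
F2 | step 6 | methyl (3R,4S)-2-{[4-(benzyloxy)-3-methoxyphenyl](hydroxy)methyl}-4-[4-(benzyloxy)-3-methoxyphenyl]-3-{[dimethyl(propan-2-yloxy)silyl]methyl}-4-[(triethylsilyl)oxy]butanoate (diastereomer mixture) | COc1cc([C@@H](O[Si](CC)(CC)CC)[C@H](C[Si](C)(C)OC(C)C)C(C(=O)OC)C(O)c2ccc(OCc3ccccc3)c(OC)c2)ccc1OCc1ccccc1
F0 | step 8 | none | none
F3 | step 1 | racemic methyl 4-[4-(benzyloxy)-3-methoxyphenyl]-4-hydroxybut-2-ynoate | COc1cc(C(O)C#CC(=O)OC)ccc1OCc1ccccc1
F4 | step 1 | methyl (S)-4-acetoxy-4-[4-(benzyloxy)-3-methoxyphenyl]but-2-ynoate | COc1cc([C@@H](C#CC(=O)OC)OC(C)=O)ccc1OCc1ccccc1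
F0 | step 10 | none | none
A1 | alternative 1 | (5S)-5-{[(1S,2R,5S)-5-methyl-2-(propan-2-yl)cyclohexyl]oxy}furan-2(5H)-one | O=C1C=C[C@@H](O[C@H]2C[C@@H](C)CC[C@@H]2C(C)C)O1
A2 | alternative 1 | 2-[4-(benzyloxy)-3-methoxyphenyl]-1,3-dithiane | COc1cc(C2SCCCS2)ccc1OCc1ccccc1
A3 | alternative 1 | 3-{[4-(benzyloxy)-3-methoxyphenyl](hydroxy)methyl}-4-{2-[4-(benzyloxy)-3-methoxyphenyl]-1,3-dithian-2-yl}-5-(menthyloxy)dihydrofuran-2(3H)-one, 3,4-trans-4,5-trans | O=C1[C@@H]([C@H](O)c2ccc(OCc3ccccc3)c(OC)c2)[C@H](C2(c3ccc(OCc4ccccc4)c(OC)c3)SCCCS2)[C@@H](O[C@H]2C[C@@H](C)CC[C@@H]2C(C)C)O1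
A4 | alternative 2 | methyl 4-[(4S)-4-benzyl-2-oxo-1,3-oxazolidin-3-yl]-4-oxobutanoate | COC(=O)CCC(=O)N1[C@@H](Cc2ccccc2)COC1=O
A5 | alternative 2 | (4S)-4-benzyl-3-{[(2S,3R)-2-[4-(benzyloxy)-3-methoxyphenyl]-5-oxotetrahydrofuran-3-yl]carbonyl}-1,3-oxazolidin-2-one | O=C1O[C@H](c2ccc(OCc3ccccc3)c(OC)c2)[C@H](C(=O)N2[C@@H](Cc3ccccc3)COC2=O)C1
A6 | alternative 3 | 3-{1-[4-(benzyloxy)-3-methoxybenzoyl]-2-(benzyloxy)ethyl}-4-[3-methoxy-4-(pivaloyloxy)phenyl]oxetan-2-one (C5 epimeric to the target, C3 and C4 as in the target) | O=C1O[C@@H](c2ccc(OC(=O)C(C)(C)C)c(OC)c2)[C@H]1[C@@H](COCc1ccccc1)C(=O)c1ccc(OCc2ccccc2)c(OC)c1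
A7 | alternative 3 | (2S,3R,4S,5S)-5-[4-(benzyloxy)-3-methoxyphenyl]-4-[(benzyloxy)methyl]-2-[3-methoxy-4-(pivaloyloxy)phenyl]tetrahydrofuran-3-carboxylic acid | COc1cc([C@H]2O[C@H](c3ccc(OC(=O)C(C)(C)C)c(OC)c3)[C@H](C(=O)O)[C@H]2COCc2ccccc2)ccc1OCc1ccccc1
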